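At 3.0 min, the early time asked, the flask is younger than any reading we hold, the first being at 2.00 h in the midnight run. We carry one quantity, the charge ratio: other conformer per substrate as charged, 0.250 in this flask.

| flask | substrate | other conformer | remark | time |
|---|---|---|---|---|
| spring | 0.40 M | 0.10 M | the very flask that is asked about, followed so far |  |
| midnight | 0.40 M | 0.20 M | run made earlier |  |
| flask | 0.40 M | 0.100 M |  | 40 h |

- spring (time / h: target / %, isomer of the product A / %): 4.00: 25, 10; 8.00: 31, 12; 12.0: 32, 17; 15.0: 28, 20
- midnight (time / h: target / %, isomer of the product A / %): 2.00: 18, 3; 6.00: 32, 11; 10.0: 32, 16; 15.0: 31, 20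

(standard deviation of a reading: 1.5 percentage points)

- share of target in target plus isomer of the product A at 3.0 min
- share of target in target plus isomer of the product A at 40 h



We suppose that a molecule's fork is its conformation: as substrate it goes to target, as other conformer to isomer of the product A. In the first instants the two flows should then follow the charge ratio. The midnight run charged 0.500, twice that, yet at 15.0 h isomer of the product A reads 20% in both runs, so we take the charge to be forgotten by then. In the spring run, target reads 31% at 8.00 h and 28% at 15.0 h, while isomer of the product A climbs from 12% to 20%, and the share reads 58.3% at 15.0 h. Our own reckoning differs from the forecast: we put the share at 3.0 min below the 85.7% read at 2.00 h in the midnight run, and the share at 40 h somewhat below that last spring reading.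

The forecast gives 88% (78% to 97%), “poorly defined by data”, and 29% (13% to 47%).

The flask gives 66.5% at 3.0 min and 52.6% at 40 h.

    substrate ⇌ other conformer (K = 0.0820, k = 2.80 h⁻¹)
    substrate → target (k = 0.120 h⁻¹)
    other conformer → isomer of the product A (k = 0.400 h⁻¹)
    other conformer ⇌ third conformer (K = 0.370, k = 0.680 h⁻¹)
    third conformer → third product (k = 0.0380 h⁻¹)
    other conformer ⇌ dormant form (K = 10.0, k = 0.0800 h⁻¹)
    target ⇌ isomer of the product B (K = 2.40, k = 0.120 h⁻¹)

The charge ratio now gets its multiplier, the selectivity factor 3.33, the rate constant to isomer of the product A over that to target. Other conformer is 20.0% of substrate plus other conformer at charge and 7.58% once the two are mixed; that gap relaxes by their interconversion, both ways together, with half-life 1.13 min, so on average 0.456 of it survives over 3.0 min. The flows then give 66.3% for this flask. The neighbouring flask with 0.10 M of substrate has a charge ratio of 1.00; the same reckoning gives 44.9%, and that flask gave 45.1%.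

The data are calculated with constants of no real substance; the scatter is artificial.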